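**Strategy**

Prostanoid numbering is used (C1 carboxyl, C6 ketone, ring C8–C12, C13=C14, C15 carbinol). The route rests on disconnecting the C12–C13 bond between the cyclopentane and the (E)-alkenyl chain. An (S,E)-alkenylcopper reagent adds to C12 of (R)-4-silyloxycyclopent-2-enone anti to the C11 silyloxy group, and the C8 enolate so formed is trapped in the same flask by methyl 6-nitrohept-6-enoate, whose nitro carbon is the latent C6 ketone. One operation thus forms C12–C13 and C7–C8 and sets the trans,trans C11/C12/C8 array of the five-membered ring; it exploits the C9 carbonyl, which activates C12 and C8 in turn, and its 1,4-relationship to C6. Reduction, Nef reaction and deprotection follow.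

Key step: step 6

Remark on the chemistry: the target is drawn as the open-chain 6-ketone, which equilibrates with its 6,9-hemiketal; compounds 18 and 19 are written in the keto form. The nitro-bearing C6 in 14–17 is a mixture of epimers that converges in step 8. TBS = tert-butyldimethylsilyl.

**Route**

Step 1
Reactants: 1 (S)-oct-1-yn-3-ol
Product: 2 (S)-3-(tert-butyldimethylsilyloxy)oct-1-yne
Conditions: TBSCl, imidazole, DMF, rt
Reagents that add atoms: tert-butyldimethylsilyl chloride, CC(C)(C)[Si](C)(C)Cl
Why: Imidazole-promoted silylation of the secondary propargylic alcohol (TBS ether formation) should proceed at oxygen only and leaves the purchased (S) centre, the future C15, untouched.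

Step 2
Reactants: 2 (S)-3-(tert-butyldimethylsilyloxy)oct-1-yne
Product: 4 (S,E)-3-(tert-butyldimethylsilyloxy)-1-iodooct-1-ene, via alkenylzirconocene chloride 3 (not isolated)
Conditions: Cp2Zr(H)Cl, THF, rt; then I2, 0 °C
Reagents that add atoms: iodine, II
Why: Schwartz hydrozirconation adds Zr–H syn across the terminal alkyne with zirconium at the unhindered terminus, and iodinolysis of the C–Zr bond goes with retention, so the (E)-alkenyl iodide should form as one regio- and stereoisomer (hydrozirconation–iodination).

Step 3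
Reactants: 5 methyl 6-bromohexanoate
Product: 6 methyl 6-nitrohexanoate
Conditions: NaNO2, phloroglucinol, DMF, rt
Reagents that add atoms: sodium nitrite, [Na+].[O-]N=O
Why: Kornblum substitution, in which nitrite displaces the primary bromide by SN2 mainly through nitrogen in DMF while phloroglucinol scavenges the alkyl nitrite side product; no stereocentre is involved.

Step 4
Reactants: 6 methyl 6-nitrohexanoate
Product: 7 methyl 7-hydroxy-6-nitroheptanoate (racemic)
Conditions: (CH2O)n (1.0 equiv), cat. NaOMe, MeOH, 0 °C to rt; AcOH quench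
Reagents that add atoms: formaldehyde (from paraformaldehyde), C=O
Why: Henry (nitroaldol) addition of the nitronate to formaldehyde, where one equivalent of formaldehyde limits double hydroxymethylation and methoxide in methanol cannot scramble the methyl ester; the new centre is racemic and is removed in step 5.

Step 5
Reactants: 7 methyl 7-hydroxy-6-nitroheptanoate
Product: 9 methyl 6-nitrohept-6-enoate, via mesylate 8 (not isolated)
Conditions: MsCl, Et3N, CH2Cl2, −20 to 0 °C; cold aqueous work-up, used at once
Reagents that add atoms: none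
Why: Mesylation of the primary alcohol followed by E1cB elimination through the nitronate (dehydration of a β-nitro alcohol) should give the 1,1-disubstituted nitroalkene, which is kept cold and used directly because it polymerises readily.

Step 6
Reactants: 4 (S,E)-3-(tert-butyldimethylsilyloxy)-1-iodooct-1-ene; 10 (R)-4-(tert-butyldimethylsilyloxy)cyclopent-2-en-1-one; 9 methyl 6-nitrohept-6-enoate
Product: 15 methyl (11α,13E,15S)-11,15-bis(tert-butyldimethylsilyloxy)-6-nitro-9-oxoprost-13-en-1-oate (C6 epimers), via alkenyllithium 11 (not isolated), via alkenylcopper phosphine complex 12 (not isolated), via cyclopentenolate 13 (not isolated), via nitronate 14 (not isolated)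
Conditions: 4, t-BuLi (2 equiv), Et2O, −78 °C; CuI, n-Bu3P, THF, −78 °C; 10, −78 °C; then 9, −78 to −40 °C; aq. NH4Cl
Reagents that add atoms: none
Why: Iodine–lithium exchange (retention of the E geometry) and transmetalation give the phosphine-stabilised alkenylcopper 12, which adds 1,4 to enone 10 (π-complex, β-cuprio(III) enolate, reductive elimination) to form the C12–C13 bond; enolate 13 then attacks the unsubstituted CH2 terminus of nitroalkene 9 (Michael addition) to form C7–C8, and nitronate 14 is protonated on quench. The closest known reaction type is the tandem conjugate addition–enolate trapping (three-component coupling) of 4-silyloxycyclopentenones, here with a nitroalkene as the Michael acceptor. No ring is closed. C12 is controlled by the C11 silyloxy group of 10, the copper reagent entering anti to it, and C8 by the new C12 substituent, the nitroalkene approaching the enolate face anti to it, which gives the 11,12-trans/8,12-trans array; C15 is carried in from 4 and the C6 nitro centre is not controlled because step 8 removes it. The step needs 1,4- over 1,2-addition and capture of the kinetic enolate faster than proton transfer, which would equilibrate it and expel the C11 silyloxy group; the soft organocopper secures the first and the very high electrophilicity of the nitroalkene at −78 °C, with the product stored as an unreactive nitronate, the second.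

Step 7
Reactants: 15 methyl (11α,13E,15S)-11,15-bis(tert-butyldimethylsilyloxy)-6-nitro-9-oxoprost-13-en-1-oate
Product: 16 methyl (9α,11α,13E,15S)-11,15-bis(tert-butyldimethylsilyloxy)-9-hydroxy-6-nitroprost-13-en-1-oate (C6 epimers)
Conditions: L-Selectride (2.5 equiv), THF, −78 °C; aq. NH4Cl at −78 °C
Reagents that add atoms: none
Why: The bulky trialkylborohydride should deliver hydride to the C9 carbonyl from the β-face, anti to the adjacent C8 side chain and the C11 silyloxy group, so that the 9α-alcohol is expected to predominate (substrate-controlled ketone reduction); the ester is inert at −78 °C and the nitro group, at most deprotonated to its nitronate by the excess reagent, returns on the buffered quench.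

Step 8
Reactants: 16 methyl (9α,11α,13E,15S)-11,15-bis(tert-butyldimethylsilyloxy)-9-hydroxy-6-nitroprost-13-en-1-oate
Product: 18 (9α,11α,13E,15S)-11,15-bis(tert-butyldimethylsilyloxy)-9-hydroxy-6-oxoprost-13-en-1-oic acid, via dilithium nitronate carboxylate 17 (not isolated)
Conditions: LiOH·H2O, THF/MeOH/H2O, 0 °C to rt; then aq. TiCl3, NH4OAc (pH ≈ 6), rt; extraction at pH 4–5
Reagents that add atoms: lithium hydroxide, [Li+].[OH-]; water, O
Why: Hydroxide saponifies the methyl ester and turns the nitro group into its nitronate, which Ti(III) should reduce through the oxime to the N–H imine that hydrolyses to the C6 ketone (McMurry reductive Nef reaction); with C9 already an alcohol no retro-Michael is possible, the buffered medium spares the TBS ethers, and both C6 epimers converge.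

Step 9
Reactants: 18 (9α,11α,13E,15S)-11,15-bis(tert-butyldimethylsilyloxy)-9-hydroxy-6-oxoprost-13-en-1-oic acid
Product: 19 6-keto-prostaglandin F1α, (9α,11α,13E,15S)-9,11,15-trihydroxy-6-oxoprost-13-en-1-oic acid
Conditions: aq. HF (48%), MeCN, 0 °C to rt; buffered work-up (pH ≈ 5)
Reagents that add atoms: none
Why: Fluoride-driven cleavage of both secondary TBS ethers (desilylation) in an aqueous medium, in which the C6 ketone/6,9-hemiketal pair is the stable form and any enol ether is rehydrated; no stereocentre is affected.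

**Compound list**

1 | (S)-oct-1-yn-3-ol | CCCCC[C@H](O)C#C | starting material
2 | (S)-3-(tert-butyldimethylsilyloxy)oct-1-yne | CCCCC[C@H](O[Si](C)(C)C(C)(C)C)C#C | intermediate
3 | (S,E)-[3-(tert-butyldimethylsilyloxy)oct-1-enyl]zirconocene chloride | CCCCC[C@H](O[Si](C)(C)C(C)(C)C)/C=C/[Zr](Cl)(C1C=CC=C1)C1C=CC=C1 | intermediate
4 | (S,E)-3-(tert-butyldimethylsilyloxy)-1-iodooct-1-ene | CCCCC[C@H](O[Si](C)(C)C(C)(C)C)/C=C/I | intermediate
5 | methyl 6-bromohexanoate | COC(=O)CCCCCBr | starting material
6 | methyl 6-nitrohexanoate | COC(=O)CCCCC[N+](=O)[O-] | intermediate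
7 | methyl 7-hydroxy-6-nitroheptanoate (racemic) | COC(=O)CCCCC(CO)[N+](=O)[O-] | intermediate
8 | methyl 7-(methanesulfonyloxy)-6-nitroheptanoate (racemic) | COC(=O)CCCCC(COS(C)(=O)=O)[N+](=O)[O-] | intermediate
9 | methyl 6-nitrohept-6-enoate | COC(=O)CCCCC(=C)[N+](=O)[O-] | intermediate
10 | (R)-4-(tert-butyldimethylsilyloxy)cyclopent-2-en-1-one | O=C1C[C@@H](O[Si](C)(C)C(C)(C)C)C=C1 | starting material
11 | (S,E)-[3-(tert-butyldimethylsilyloxy)oct-1-enyl]lithium | CCCCC[C@H](O[Si](C)(C)C(C)(C)C)/C=C/[Li] | intermediate
12 | (S,E)-[3-(tert-butyldimethylsilyloxy)oct-1-enyl]copper–tributylphosphine complex | CCCCC[C@H](O[Si](C)(C)C(C)(C)C)/C=C/[Cu].CCCCP(CCCC)CCCC | intermediate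
13 | C8–C9 enolate of the conjugate adduct (drawn as the lithium enolate), 4-silyloxy and 3-alkenyl groups trans | CCCCC[C@H](O[Si](C)(C)C(C)(C)C)/C=C/[C@@H]1C=C([O-])C[C@H]1O[Si](C)(C)C(C)(C)C.[Li+] | intermediate
14 | lithium C6 nitronate of 15 | CCCCC[C@H](O[Si](C)(C)C(C)(C)C)/C=C/[C@@H]1[C@@H](CC(CCCCC(=O)OC)=[N+]([O-])[O-])C(=O)C[C@H]1O[Si](C)(C)C(C)(C)C.[Li+] | intermediate
15 | methyl (11α,13E,15S)-11,15-bis(tert-butyldimethylsilyloxy)-6-nitro-9-oxoprost-13-en-1-oate (C6 epimers; C8 and C12 chains trans, C11 oxygen trans to the C12 chain) | CCCCC[C@H](O[Si](C)(C)C(C)(C)C)/C=C/[C@@H]1[C@@H](CC(CCCCC(=O)OC)[N+](=O)[O-])C(=O)C[C@H]1O[Si](C)(C)C(C)(C)C | intermediate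
16 | methyl (9α,11α,13E,15S)-11,15-bis(tert-butyldimethylsilyloxy)-9-hydroxy-6-nitroprost-13-en-1-oate (C6 epimers) | CCCCC[C@H](O[Si](C)(C)C(C)(C)C)/C=C/[C@@H]1[C@@H](CC(CCCCC(=O)OC)[N+](=O)[O-])[C@@H](O)C[C@H]1O[Si](C)(C)C(C)(C)C | intermediate
17 | dilithium nitronate carboxylate of saponified 16 | CCCCC[C@H](O[Si](C)(C)C(C)(C)C)/C=C/[C@@H]1[C@@H](CC(CCCCC(=O)[O-])=[N+]([O-])[O-])[C@@H](O)C[C@H]1O[Si](C)(C)C(C)(C)C.[Li+].[Li+] | intermediate
18 | (9α,11α,13E,15S)-11,15-bis(tert-butyldimethylsilyloxy)-9-hydroxy-6-oxoprost-13-en-1-oic acid | CCCCC[C@H](O[Si](C)(C)C(C)(C)C)/C=C/[C@@H]1[C@@H](CC(=O)CCCCC(=O)O)[C@@H](O)C[C@H]1O[Si](C)(C)C(C)(C)C | intermediate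
19 | 6-keto-prostaglandin F1α | CCCCC[C@H](O)/C=C/[C@@H]1[C@@H](CC(=O)CCCCC(=O)O)[C@@H](O)C[C@H]1O | target

**Summary**

Total step count: 9. Longest linear sequence: 7 steps (5 → 6 → 7 → 9 → 15 → 16 → 18 → 19, steps 3–9).

**Steps most likely to fail**

1. Step 6. The enolate may be captured too slowly, so that proton transfer equilibrates it and the C11 silyloxy group is eliminated, or the nitroalkene may polymerise under the basic conditions. The fallback sets out from 4 and 10 and comes back at 18, introducing the acid chain as a propargylic iodide. Purchased methyl 7-hydroxyhept-5-ynoate F1 is converted with I2, PPh3 and imidazole into methyl 7-iodohept-5-ynoate F2. Alkenyllithium 11 from 4 is turned into the lithium alkenyl(dimethyl)zincate with Me2Zn and added to 10, and the zinc enolate is alkylated with F2 in THF/HMPA to give the 5,6-didehydro-PGE2 derivative F3. L-Selectride should then give the 9α-alcohol F4. Pd(II)- or Au(I)-catalysed 5-exo-dig addition of the C9 hydroxyl to C6 of the alkyne gives the (Z)-enol ether F5, which dilute aqueous acid (pH 3–4) hydrolyses to the 6-oxo methyl ester F6. Saponification with LiOH delivers 18.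

2. Step 8. The reduction may stop at the oxime stage, or the acidic Ti(III) medium may cleave a silyl ether before the imine is hydrolysed. The fallback sets out from 16 and comes back at 18, dividing the Nef reaction into separate operations. SnCl2·2H2O, PhSH and Et3N reduce the secondary nitro group to the oxime methyl ester F7. LiOH saponifies it to the oxime acid F8. Exchange deoximation with aqueous glyoxylic acid and NaOAc then releases the C6 ketone of 18.

3. Step 5. The soluble amine base may start anionic polymerisation of the 1,1-disubstituted nitroalkene as it forms. The fallback sets out from 7 and comes back at 9. Acetylation with Ac2O and catalytic H2SO4 gives the storable methyl 7-acetoxy-6-nitroheptanoate F9. Acetic acid is then eliminated over solid Na2CO3 in refluxing benzene immediately before step 6, so that no soluble base is present when 9 is formed.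

**Further compounds**

F1 | step 6 | methyl 7-hydroxyhept-5-ynoate | COC(=O)CCCC#CCO
F2 | step 6 | methyl 7-iodohept-5-ynoate | COC(=O)CCCC#CCI
F3 | step 6 | methyl (11α,13E,15S)-11,15-bis(tert-butyldimethylsilyloxy)-9-oxoprost-13-en-5-yn-1-oate | CCCCC[C@H](O[Si](C)(C)C(C)(C)C)/C=C/[C@@H]1[C@@H](CC#CCCCC(=O)OC)C(=O)C[C@H]1O[Si](C)(C)C(C)(C)C
F4 | step 6 | methyl (9α,11α,13E,15S)-11,15-bis(tert-butyldimethylsilyloxy)-9-hydroxyprost-13-en-5-yn-1-oate | CCCCC[C@H](O[Si](C)(C)C(C)(C)C)/C=C/[C@@H]1[C@@H](CC#CCCCC(=O)OC)[C@@H](O)C[C@H]1O[Si](C)(C)C(C)(C)C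
F5 | step 6 | methyl (5Z,9α,11α,13E,15S)-11,15-bis(tert-butyldimethylsilyloxy)-6,9-epoxyprosta-5,13-dien-1-oate | CCCCC[C@H](O[Si](C)(C)C(C)(C)C)/C=C/[C@@H]1[C@H]2C/C(=C/CCCC(=O)OC)O[C@H]2C[C@H]1O[Si](C)(C)C(C)(C)C
F6 | step 6 | methyl (9α,11α,13E,15S)-11,15-bis(tert-butyldimethylsilyloxy)-9-hydroxy-6-oxoprost-13-en-1-oate | CCCCC[C@H](O[Si](C)(C)C(C)(C)C)/C=C/[C@@H]1[C@@H](CC(=O)CCCCC(=O)OC)[C@@H](O)C[C@H]1O[Si](C)(C)C(C)(C)C
F7 | step 8 | methyl (9α,11α,13E,15S)-11,15-bis(tert-butyldimethylsilyloxy)-9-hydroxy-6-(hydroxyimino)prost-13-en-1-oate | CCCCC[C@H](O[Si](C)(C)C(C)(C)C)/C=C/[C@@H]1[C@@H](CC(CCCCC(=O)OC)=NO)[C@@H](O)C[C@H]1O[Si](C)(C)C(C)(C)C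
F8 | step 8 | (9α,11α,13E,15S)-11,15-bis(tert-butyldimethylsilyloxy)-9-hydroxy-6-(hydroxyimino)prost-13-en-1-oic acid | CCCCC[C@H](O[Si](C)(C)C(C)(C)C)/C=C/[C@@H]1[C@@H](CC(CCCCC(=O)O)=NO)[C@@H](O)C[C@H]1O[Si](C)(C)C(C)(C)C
F9 | step 5 | methyl 7-acetoxy-6-nitroheptanoate | COC(=O)CCCCC(COC(C)=O)[N+](=O)[O-]
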